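The numbers of this flask are those of an exercise; the flask was simulated.

A small charge of solid substrate meets twice its amount of partner in this flask, yet the partner also decomposes by itself, so the flask is a race for partner.

solid substrate 0.094 M; partner 0.188 M; time 15 d

    starting material + partner → intermediate + by-product (k1 = 6.6 × 10⁻⁵ L mol⁻¹ s⁻¹)
    intermediate ⇌ target (K2 = 3.1, k2 = 8.8 × 10⁻⁵ s⁻¹)
    intermediate ⇌ isomer of the product (K3 = 2.9, k3 = 3.8 × 10⁻⁵ s⁻¹)
    solid substrate ⇌ starting material, rate k4*(cs4 - [starting material]) while solid is left; crystals form when [starting material] > cs4 (cs4 = 0.077 M, k4 = 3.7 × 10⁻⁵ s⁻¹)
    partner → decomposed reagent (k5 = 5.6 × 10⁻⁶ s⁻¹)

- how much target there is at 15 d, in percent of the solid substrate charged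
- how much starting material there is at 15 d, in percent of the solid substrate charged
- amount of target if the flask were left three thousand times as long, in percent of the solid substrate charged

Count amounts in fractions of the substrate charge, and take the ratio of the decomposition constant to the coupling constant times the charge as the tie fraction, 0.903, a selectivity factor between the two consumers of partner: with a fraction a of starting material standing, coupling takes a over a plus the tie fraction of the partner being used. You estimate the lag with which starting material arrives as 0.313 d, the inverse of the dissolution coefficient, and you let partner decay undisturbed for that long, which leaves a usable supply of 1.72 charges.

Your first way follows starting material: it falls as exp(-E), where the exposure E is the supply divided by the tie fraction plus a, and with a held at 0.5 you get 29.4% left. Your second way is the balance of partner, which needs no mean value, since the supply must equal the fraction consumed plus the tie fraction times E. Put that first answer in and it demands 1.81 charges, more than the supply, so the first way cheats with its middle value of a. You compute the correction, one Newton step of 2.3 percentage points, and your estimate of the starting material left comes to 31.7%.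

In this flask the partner's half-life by decomposition alone, 1.4 d, is shorter than the run, so you take the coupling as finished by the asked time, and the forward half-lives of the intermediate's two conversions, 0.091 d and 0.21 d, are shorter still, so you let the converted material split by equilibrium, with a target share of 44.3%. That makes 30.3% of target at the asked time, and 30.3% after the long wait.

The forecast gives 30% of target, 32% of starting material and 30% of target after the long wait, holding that “waiting longer does not change that amount”. The simulation gives 30.0%, 32.2% and 30.0%.

The shortfall in conversion is mainly due to the decomposition of partner: this flask converts 67.8% of the solid substrate, and the same run without that step converts >99.9%. Carry the tie fraction to the neighbour flask charged with 0.047 M of partner: its supply is 0.430 charges, the first way leaves 73.6%, and the Newton step raises that to 78.6%. That neighbour flask holds 79.5% of starting material at 15.0 d.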